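## The problem

Helihumulone (16) is a dearomatised acylphloroglucinol: one six-membered carbocycle in which every carbon is functionalised. Numbering the ring from its sp3 carbon, C1 carries a methoxy and a prenyl group, C2 is a ketone, C3 carries the 3-phenylpropanoyl group, C4 and C6 are enolised carbonyls and C5 carries the second prenyl group (these ring numbers are used throughout and are independent of the locants in systematic names). The only stereocentre is the quaternary C1, (R) in the tautomer drawn; nothing else in the molecule can relay or correct it, and with neither a hydrogen nor a free hydroxyl it cannot be adjusted afterwards. The methoxy group sits on a tertiary carbon between two carbonyls, where late O-methylation is unrealistic, so it should arrive with a building block. The sensitive parts are three: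

- the two trisubstituted alkenes, which add HX and cyclise onto neighbouring enol oxygens to chromans under strong acid;
- the strongly acidic, chelating tricarbonyl array around C3, which quenches basic organometallics;
- the 2,2-disubstituted 1,3-dicarbonyl unit at C1, which hard nucleophiles cleave by retro-Claisen reaction unless its flanks are enolised.

Three different carbon substituents must be placed on C1, C3 and C5 of one trione, and C5 must be prenylated once only. What opens a short route is that, seen from C1, the ring halves C2–C3–C4 and C6–C5–C4 differ only in what C3 and C5 carry: cutting C3–C4 and levelling both ends to thioesters gives a chain with two identical β-keto thioester arms on a prochiral C1. Closing that chain by letting the methylene of one arm acylate on the thioester of the other makes the ring, the C3–C4 bond and the stereocentre at once, and leaves a thioester on C3 as the future acyl group.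

## Retrosynthesis

**16 ⇒ 12 + 14.** The last bond made is the one between the side-chain carbonyl carbon on C3 and its α-methylene. The neighbouring cut, between C3 and that carbonyl carbon, would need C-acylation of a ring with a free C3–H, with enol oxygens as competing sites. Cutting one bond further out leaves the carbonyl carbon on the ring as the thioester 12 and removes the phenethyl unit as the zinc reagent 14. The forward reaction must make a ketone from a thioester beside two free enols, a ring ketone and two alkenes, which is what the Fukuyama coupling does. 14 comes in one step from (2-iodoethyl)benzene (13).

**12 ⇒ 10 + 2.** The C5–CH2 bond of the ring prenyl group is cut, giving 10 and prenyl bromide (2). This prenyl group cannot be carried through ring formation, because a substituent on one arm of the open chain would end the equivalence of the arms on which the stereochemical plan rests. In 10, C5 is the only ring carbon bearing hydrogen and lies between two carbonyls. The forward step is therefore a C-alkylation of a cyclic 1,3-dicarbonyl dianion that must stop after one prenyl group.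

**10 ⇒ 9.** The ring is opened at C3–C4. Of the ring bonds, this is the one whose cleavage, with C4 taken to the thioester level, gives a chain (9) in which the two remaining substituents on C1 are the same β-keto thioester. Cuts at C1–C2 or C2–C3 give chains with unlike ends and a C1 that is already stereogenic or planar. 9 has no ring and no stereocentre. The forward reaction is an intramolecular Claisen condensation in which a chiral, redox-inert Lewis acid with a weak amine base must decide which enantiotopic arm becomes the nucleophile. It must favour carbon over oxygen acylation and must not be reversible. The thioester it leaves on C3 is the acyl precursor needed in the last step.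

**9 ⇒ 6 + 7.** The two bonds between the ketone carbons (C2, C6) and the arm methylenes (C3, C5) are cut together, giving the malonyl dichloride 6 and two molecules of S-ethyl thioacetate (7), used as its lithium enolate 8. Symmetry lets one operation build both arms. The reverse order, quaternising C1 of a preformed 3,5-dioxoheptanedioate, would face three competing acidic sites. The forward step is a double crossed Claisen acylation that must be run and quenched cold so that 9 does not close prematurely.

**6 ⇒ 5 ⇒ 4 ⇒ 1 + 2.** 6 is traced through the diacid 5 to the diester 4, and the C1–CH2 bond of the first prenyl group is cut to dimethyl methoxymalonate (1) and 2. The tertiary methoxy group is thus bought, and the quaternary carbon is made by alkylating a malonate with a single acidic hydrogen. 4, 5 and 6 have no α-hydrogen, so ketene formation and over-alkylation are excluded. The only demands are a saponification and an acid chloride formation that spare the alkene and avoid decarboxylation.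

## Roads not taken

**Alternative 1:** The cut is at C1–C6 and leads to the racemic 2-pyranone A1, in which C6 is the lactone carbonyl and C1 a secondary carbon on the side chain. In the forward key step a chiral quaternary ammonium aryloxide would open the lactone to an aryl ester, the dienolate would shift to the planar C1=C2 enolate, and this would C-acylate on C6 to give A2. (A2 is named (S) only because the ranking of C2 and C6 changes; its spatial arrangement is that of 16.)
- Merits: both enantiomers of A1 converge on one product; the C5 prenyl group and a differentiated C4 oxygen are in place before the ring forms, so the mono-prenylation problem of the chosen route does not arise; no stoichiometric metal is needed.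
- Weak points: the stereo-determining event is acylation of a fully substituted, acyclic α-methoxy enolate whose geometry and face are held only by an ion pair. The aromatic 2-pyranone is reluctant to open, and the opened dienolate should reclose through oxygen more easily than it acylates at C1. A2 is a 2,2-disubstituted 1,3-diketone exposed to retro-Claisen cleavage by the same aryloxide. Afterwards C3 must still be acylated and the C4 methyl enol ether cleaved under conditions the prenyl groups tolerate poorly.
- Comparison: in placing the C5 prenyl group early this road is better. The chosen plan sets against that a rigid, chelated nucleophile, a product protected as its enolate the moment it forms, a C3 acyl handle delivered by the ring closure, and no late deprotection.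

**Alternative 2:** The cut is at C1–C2 and leads to the keto aldehyde A3, whose C2 is an aldehyde and whose C1 and C6 form a 1,2-diketone. A chiral N-heterocyclic carbene would convert the aldehyde into an acyl anion equivalent that adds to the C1 ketone (intramolecular crossed benzoin reaction) to give the tertiary alcohol A4.
- Merits: enantioselective aldehyde–ketone benzoin closures of six-membered rings are established, so this bond-forming step is closer to known chemistry than the chosen one, and it is catalytic with no leaving group to manage.
- Weak points: the closure delivers a hydroxyl where 16 has a methoxy group. Methylating a tertiary α-ketol flanked by two carbonyls, in a molecule with a far more acidic C3 methylene, is not credible without protecting-group steps and invites the α-ketol shift (ring contraction) typical of humulone-type acyloins. A3 is a masked tricarbonyl with a β-alkoxy-β,γ-unsaturated aldehyde, a defined (E)-enol ether and a hydration-prone diketone, and attack at C6 (five-membered ring) competes. C3 acylation and enol ether cleavage remain as in alternative 1.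
- Comparison: the chosen plan concedes the better precedent of the bond-forming step. It sets against it a methoxy group present from the first compound, a precursor made in four steps from stable materials, and an endgame without ether formation or cleavage.

**Alternative 3:** The cut is at C2–C3, after the stereocentre has been set on an open chain. The prochiral diester 4 of the present route would be hydrolysed by an esterase to the half ester A5, the acid end extended to the acyclic diketo ester A6, and the terminal carbanion of the dianion of A6 would attack the methyl ester (Dieckmann-type closure) to give A7, which then needs C3 acylation.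
- Merits: every step is a known reaction type; the stereocentre is fixed early and cannot racemise; the C5 prenyl group enters with the diketone; the step count equals or is one below that of the chosen route. In risk per step this is the more conservative plan.
- Weak points: the esterase must distinguish two ester groups whose surroundings differ only in methoxy versus prenyl, and its sense and level of selection on such a substrate cannot be chosen or predicted. Making A6 needs C-acylation of the more substituted enolate of an unsymmetrical ketone by a neopentyl-type acid chloride, with regiochemistry and O-acylation to control. The dianion closure uses strong base beside an α-alkoxy β-keto ester that can fragment by retro-Claisen reaction. The acyl group must still be put on C3 at the end.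
- Comparison: against the safer reaction types the chosen plan sets control by a ligand available in both antipodes, construction of both arms in one operation, and a ring closure that installs the C3 acyl carbon. It also keeps this road open, since its endgame fallback passes through the ring system of A7.

Key step: step 5

Remark on the chemistry: 10, 12 and 16 are tautomeric mixtures; each is drawn and named as one tautomer, and the descriptor (R) at C1 refers to that drawing.
Remark on the chemistry: the sense of induction of the bis(oxazoline) complex in step 5 cannot be predicted with confidence. Both antipodes of the ligand are commercial; the one that gives the (R)-series is chosen from the result of the first run.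

## Route

Step 1
Reactants: 1 dimethyl 2-methoxypropanedioate (dimethyl methoxymalonate); 2 1-bromo-3-methylbut-2-ene (prenyl bromide)
Product: 4 dimethyl 2-methoxy-2-(3-methylbut-2-enyl)propanedioate, via sodium enolate of the malonate 3 (not isolated)
Conditions: NaH (1.1 equiv), THF/DMF, 0 °C; then 2 (1.1 equiv), 0 °C to rt
Reagents that add atoms: none
Why: Malonate alkylation (SN2): the tertiary enolate 3 attacks the unhindered CH2 terminus of the primary allylic bromide, and 4 has no acidic hydrogen left, so a second alkylation is impossible.

Step 2
Reactants: 4 dimethyl 2-methoxy-2-(3-methylbut-2-enyl)propanedioate
Product: 5 2-methoxy-2-(3-methylbut-2-enyl)propanedioic acid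
Conditions: KOH (3 equiv), MeOH/H2O, 50 °C; then cold 1 M HCl to pH 2, EtOAc extraction, evaporation below 30 °C
Reagents that add atoms: potassium hydroxide, [K+].[OH-]
Why: Saponification of both methyl esters; a fully substituted malonic acid decarboxylates only on heating, so cold acidification and cool evaporation should deliver the diacid with the alkene intact.

Step 3
Reactants: 5 2-methoxy-2-(3-methylbut-2-enyl)propanedioic acid
Product: 6 2-methoxy-2-(3-methylbut-2-enyl)propanedioyl dichloride
Conditions: (COCl)2 (2.5 equiv), DMF (cat.), CH2Cl2, 0 °C to rt, argon sweep; evaporated and used crude
Reagents that add atoms: oxalyl chloride, O=C(Cl)C(=O)Cl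
Why: Acid chloride formation through the chloroiminium salt from oxalyl chloride and DMF; with no α-hydrogen there is no ketene pathway, and sweeping out HCl at low temperature protects the trisubstituted alkene.

Step 4
Reactants: 6 2-methoxy-2-(3-methylbut-2-enyl)propanedioyl dichloride; 7 S-ethyl ethanethioate (S-ethyl thioacetate)
Product: 9 S,S-diethyl 4-methoxy-4-(3-methylbut-2-enyl)-3,5-dioxoheptanebis(thioate), via lithium enolate of the thioacetate 8 (not isolated)
Conditions: 7 (4.2 equiv), LiN(SiMe3)2 (4.2 equiv), THF, −78 °C; then 6 added dropwise, −78 °C; quenched at −78 °C with 1 M HCl
Reagents that add atoms: none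
Why: Crossed Claisen acylation of a thioester lithium enolate by an acid chloride, run at both ends of 6; inverse addition into excess 8 lets intermolecular C-acylation outrun intramolecular O-acylation. The second two equivalents of 8 store each new β-keto thioester as its unreactive lithium enolate (returning 7), and the cold acidic quench prevents base-induced, racemic ring closure.

Step 5
Reactants: 9 S,S-diethyl 4-methoxy-4-(3-methylbut-2-enyl)-3,5-dioxoheptanebis(thioate)
Product: 10 S-ethyl (5R)-2-hydroxy-5-methoxy-5-(3-methylbut-2-enyl)-4,6-dioxocyclohex-1-ene-1-carbothioate
Conditions: Mg(OTf)2 (20 mol%), 2,2'-(propane-2,2-diyl)bis(4-phenyl-4,5-dihydro-1,3-oxazole) (22 mol%, the enantiomer that delivers (5R)-10), N-methylmorpholine (1.1 equiv), 4 Å molecular sieves, CHCl3, −20 to 0 °C, argon sweep of the headspace; cold 1 M HCl work-up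
Reagents that add atoms: none
Why: Proposed new method: the complex of Mg(OTf)2 with the chiral bis(oxazoline) binds one β-keto thioester arm of 9 as a six-membered chelate, with the C1 methoxy oxygen as a third donor on the octahedral divalent magnesium; N-methylmorpholine removes the acidified C3 hydrogen (soft enolisation), the enolate carbon adds to the thioester carbonyl of the other arm through a closed six-membered transition state, and the tetrahedral intermediate expels ethanethiolate. The thiolate is quenched within the ion pair by the new C3–H, which lies between three carbonyls and is far more acidic than EtSH, so 10 is stored as its enolate, the thiol leaves with the argon stream and no free thiolate remains to re-open the ring. The closest known reaction types are the soft-enolisation Claisen acylation of thioesters with divalent magnesium and a tertiary amine, the magnesium bis(oxazoline)/amine-catalysed Michael addition of 1,3-dicarbonyl compounds, the catalytic desymmetrising aldol closure of 2,2-disubstituted 1,3-diketones and the Claisen cyclases of polyketide biosynthesis. The six-membered ring closes in a 6-(enolendo)-exo-trig mode and forms the C3–C4 bond. C1 becomes a stereocentre through the choice of which enantiotopic arm is the nucleophile: with the methoxy oxygen held in the chelate plane, the prenyl group and the second arm lie on opposite faces of the enolate, the ligand shields one face, and only the complex whose free arm lies on the open face can close, while the other returns to 9 (Curtin–Hammett situation). The step needs arm selectivity, C- over O-acylation and a slow uncatalysed reaction; chelation of both enolate oxygens leaves carbon as the nucleophilic site, and a base as weak as N-methylmorpholine should enolise only metal-bound 9. Divalent magnesium replaces the more usual Cu(OTf)2 because divalent copper is reduced by thiols to CuSEt (monovalent copper) and diethyl disulfide, which would destroy the catalyst as soon as product forms.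

Step 6
Reactants: 10 S-ethyl (5R)-2-hydroxy-5-methoxy-5-(3-methylbut-2-enyl)-4,6-dioxocyclohex-1-ene-1-carbothioate; 2 1-bromo-3-methylbut-2-ene
Product: 12 S-ethyl (5R)-2,4-dihydroxy-5-methoxy-3,5-bis(3-methylbut-2-enyl)-6-oxocyclohexa-1,3-diene-1-carbothioate, via dilithium dienolate 11 (not isolated)
Conditions: LiN(SiMe3)2 (2.1 equiv), THF, −78 °C; then 2 (1.0 equiv), −78 °C to rt; cold 1 M HCl work-up
Reagents that add atoms: none
Why: C-alkylation of the dianion of a cyclic tricarbonyl compound, as in the prenylation of acylphloroglucinols: in 11 the last-formed anion makes C5 the most nucleophilic carbon while C3 is blocked by the thioester. Lithium in THF and a soft allylic bromide favour carbon over oxygen, the limiting amount of 2 restrains a second alkylation, and the non-nucleophilic amide base leaves the thioester and quaternary C1 untouched.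

Step 7
Reactants: 13 (2-iodoethyl)benzene
Product: 14 iodo(2-phenylethyl)zinc
Conditions: Zn dust (1.5 equiv, activated with 1,2-dibromoethane and Me3SiCl, 5 mol% each), THF, 40 °C; used as a titrated solution
Reagents that add atoms: zinc, [Zn]
Why: Direct oxidative insertion of activated zinc metal into a primary alkyl iodide gives the alkylzinc iodide.

Step 8
Reactants: 12 S-ethyl (5R)-2,4-dihydroxy-5-methoxy-3,5-bis(3-methylbut-2-enyl)-6-oxocyclohexa-1,3-diene-1-carbothioate; 14 iodo(2-phenylethyl)zinc
Product: 16 helihumulone [(6R)-3,5-dihydroxy-6-methoxy-4,6-bis(3-methylbut-2-enyl)-2-(3-phenylpropanoyl)cyclohexa-2,4-dien-1-one], via bis(iodozinc) dienolate 15 (not isolated)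
Conditions: 14 (4 equiv), PdCl2(PPh3)2 (10 mol%), toluene/THF, rt; cold 1 M HCl work-up
Reagents that add atoms: none
Why: Fukuyama coupling: two equivalents of 14 are spent on the two enol protons to give 15, whose thioester adds oxidatively to zerovalent palladium (formed from the divalent precatalyst by 14), transmetalates with a further equivalent of 14 and reductively eliminates the ketone. Alkylzinc iodides do not add to ketones or alkenes, and the new acyl group becomes part of a chelated tricarbonyl enolate at once, so C1 and both prenyl groups are untouched.

## Compound list

1 | dimethyl 2-methoxypropanedioate (dimethyl methoxymalonate) | COC(C(=O)OC)C(=O)OC | starting material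
2 | 1-bromo-3-methylbut-2-ene (prenyl bromide) | CC(C)=CCBr | starting material
3 | sodium enolate of 1 (sodium 1,2,3-trimethoxy-3-oxoprop-1-en-1-olate; formed in the flask) | COC(C(=O)OC)=C([O-])OC.[Na+] | intermediate
4 | dimethyl 2-methoxy-2-(3-methylbut-2-enyl)propanedioate | COC(CC=C(C)C)(C(=O)OC)C(=O)OC | intermediate
5 | 2-methoxy-2-(3-methylbut-2-enyl)propanedioic acid | COC(CC=C(C)C)(C(=O)O)C(=O)O | intermediate
6 | 2-methoxy-2-(3-methylbut-2-enyl)propanedioyl dichloride | COC(CC=C(C)C)(C(=O)Cl)C(=O)Cl | intermediate
7 | S-ethyl ethanethioate (S-ethyl thioacetate) | CCSC(C)=O | starting material
8 | lithium 1-(ethylsulfanyl)ethenolate (lithium enolate of 7; formed in the flask) | [Li+].[O-]C(=C)SCC | intermediate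
9 | S,S-diethyl 4-methoxy-4-(3-methylbut-2-enyl)-3,5-dioxoheptanebis(thioate) | CCSC(=O)CC(=O)C(OC)(CC=C(C)C)C(=O)CC(=O)SCC | intermediate
10 | S-ethyl (5R)-2-hydroxy-5-methoxy-5-(3-methylbut-2-enyl)-4,6-dioxocyclohex-1-ene-1-carbothioate | CO[C@@]1(CC=C(C)C)C(=O)C(C(=O)SCC)=C(O)CC1=O | intermediate
11 | dilithium dienolate of 10 (formed in the flask) | CO[C@@]1(CC=C(C)C)C(=O)C(C(=O)SCC)=C([O-])C=C1[O-].[Li+].[Li+] | intermediate
12 | S-ethyl (5R)-2,4-dihydroxy-5-methoxy-3,5-bis(3-methylbut-2-enyl)-6-oxocyclohexa-1,3-diene-1-carbothioate | CO[C@@]1(CC=C(C)C)C(=O)C(C(=O)SCC)=C(O)C(CC=C(C)C)=C1O | intermediate
13 | (2-iodoethyl)benzene | ICCc1ccccc1 | starting material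
14 | iodo(2-phenylethyl)zinc | I[Zn]CCc1ccccc1 | intermediate
15 | bis(iodozinc) dienolate of 12 (formed in the flask) | CO[C@@]1(CC=C(C)C)C(=O)C(C(=O)SCC)=C(O[Zn]I)C(CC=C(C)C)=C1O[Zn]I | intermediate
16 | helihumulone, (6R)-3,5-dihydroxy-6-methoxy-4,6-bis(3-methylbut-2-enyl)-2-(3-phenylpropanoyl)cyclohexa-2,4-dien-1-one | CO[C@@]1(CC=C(C)C)C(=O)C(C(=O)CCc2ccccc2)=C(O)C(CC=C(C)C)=C1O | target

## Step count and risks

Total step count: 8. Longest linear sequence: 7 steps (1 → 4 → 5 → 6 → 9 → 10 → 12 → 16); step 7 is a one-step side branch.

**Step 5 (key step, proposed new method).**
- What may go wrong: insufficient discrimination between the two arms, because methoxy and prenyl are both modest in size near the metal and because an amine-promoted, ligand-free closure may run alongside. Lactonisation through the enolate oxygen may compete with C-acylation. Turnover may stall if the product enolate holds on to magnesium; the remedy inside the method is a full equivalent of the complex.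
- Fallback (known chemistry), from 9 back to 10: achiral soft-enolisation Dieckmann-type closure with MgBr2·OEt2 and i-Pr2NEt in CH2Cl2 should give racemic S-ethyl 2-hydroxy-5-methoxy-5-(3-methylbut-2-enyl)-4,6-dioxocyclohex-1-ene-1-carbothioate F2. As a strong vinylogous acid, this would be resolved by fractional crystallisation of the 1-phenylethylammonium salt of the (5R)-acid F3 and released with cold dilute HCl, returning to the route at 10. The enantiomer of the amine is chosen so that this diastereomeric salt is the less soluble one.

**Step 8.**
- What may go wrong: slow oxidative addition of the electron-rich, enolate-conjugated thioester to zerovalent palladium, protonolysis of 14 beyond the two planned equivalents, or β-hydride loss leading to reduction instead of coupling.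
- Fallback, from 12 back to 16: AgO2CCF3 in wet THF cleaves the thioester by way of the acylketene. The resulting (5R)-2,4-dihydroxy-5-methoxy-3,5-bis(3-methylbut-2-enyl)-6-oxocyclohexa-1,3-diene-1-carboxylic acid F4 loses CO2 on gentle warming to (6R)-3,5-dihydroxy-6-methoxy-4,6-bis(3-methylbut-2-enyl)cyclohexa-2,4-dien-1-one F5, which stays chiral because C5 already carries its prenyl group. O-acylation with 3-phenylpropanoyl chloride and Et3N gives the enol ester (4R)-5-hydroxy-4-methoxy-4,6-bis(3-methylbut-2-enyl)-3-oxocyclohexa-1,5-dien-1-yl 3-phenylpropanoate F6. The 4-dimethylaminopyridine-catalysed O-to-C acyl shift known for cyclic 1,3-diones then moves the acyl group to C3, the only free ring carbon, returning at 16.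

**Step 4.**
- What may go wrong: after the first acylation the lithium enolate of the new β-keto thioester may attack the remaining acid chloride through oxygen and close a six-membered enol lactone. 8 may self-condense or lose thiolate if it warms. The dianion of 9 may cyclise before the quench.
- Fallback, from 5 back to 9: carbonyldiimidazole converts the diacid into 1,1'-[2-methoxy-2-(3-methylbut-2-enyl)propanedioyl]bis(1H-imidazole) F1, which is treated with Mg(O2CCH2COSEt)2 (decarboxylative Claisen condensation of a malonic half thioester under neutral conditions), returning at 9.

**Step 6.**
- What may go wrong: a second prenylation at C5 through proton exchange between the mono-alkylated anion and unreacted 11, and O-prenylation.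
- Fallback, from 10 back to 12: Tsuji–Trost prenylation of the neutral enol with Pd(PPh3)4 and methyl 2-methylbut-3-en-2-yl carbonate. Only one equivalent of base (methoxide from the carbonate) is ever released, and the soft nucleophile attacks the unsubstituted terminus of the π-prenyl complex. This returns at 12 without any new compound (F0).

## Further compounds

F1 | step 4 | 1,1'-[2-methoxy-2-(3-methylbut-2-enyl)propanedioyl]bis(1H-imidazole) | COC(CC=C(C)C)(C(=O)n1ccnc1)C(=O)n1ccnc1
F2 | step 5 | racemic S-ethyl 2-hydroxy-5-methoxy-5-(3-methylbut-2-enyl)-4,6-dioxocyclohex-1-ene-1-carbothioate | COC1(CC=C(C)C)C(=O)C(C(=O)SCC)=C(O)CC1=O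
F3 | step 5 | 1-phenylethylammonium salt of the (5R)-acid 10 (enolate of the ring hydroxyl; the cation is one enantiomer, drawn without its configuration) | CO[C@@]1(CC=C(C)C)C(=O)C(C(=O)SCC)=C([O-])CC1=O.CC([NH3+])c1ccccc1
F0 | step 6 | none | none
F4 | step 8 | (5R)-2,4-dihydroxy-5-methoxy-3,5-bis(3-methylbut-2-enyl)-6-oxocyclohexa-1,3-diene-1-carboxylic acid | CO[C@@]1(CC=C(C)C)C(=O)C(C(=O)O)=C(O)C(CC=C(C)C)=C1O
F5 | step 8 | (6R)-3,5-dihydroxy-6-methoxy-4,6-bis(3-methylbut-2-enyl)cyclohexa-2,4-dien-1-one | CO[C@@]1(CC=C(C)C)C(=O)C=C(O)C(CC=C(C)C)=C1O
F6 | step 8 | (4R)-5-hydroxy-4-methoxy-4,6-bis(3-methylbut-2-enyl)-3-oxocyclohexa-1,5-dien-1-yl 3-phenylpropanoate | CO[C@@]1(CC=C(C)C)C(=O)C=C(OC(=O)CCc2ccccc2)C(CC=C(C)C)=C1O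
A1 | alternative 1 | racemic 4-methoxy-6-(1-methoxy-4-methylpent-3-enyl)-3-(3-methylbut-2-enyl)-2H-pyran-2-one | COC(CC=C(C)C)c1cc(OC)c(CC=C(C)C)c(=O)o1
A2 | alternative 1 | (2S)-2,5-dimethoxy-2,4-bis(3-methylbut-2-enyl)cyclohex-4-ene-1,3-dione | CO[C@@]1(CC=C(C)C)C(=O)CC(OC)=C(CC=C(C)C)C1=O
A3 | alternative 2 | (3E)-3-methoxy-9-methyl-4-(3-methylbut-2-enyl)-5,6-dioxodeca-3,8-dienal | O=CC/C(OC)=C(/CC=C(C)C)C(=O)C(=O)CC=C(C)C
A4 | alternative 2 | (2S)-2-hydroxy-5-methoxy-2,4-bis(3-methylbut-2-enyl)cyclohex-4-ene-1,3-dione | O[C@@]1(CC=C(C)C)C(=O)CC(OC)=C(CC=C(C)C)C1=O
A5 | alternative 3 | (2R)-2-methoxy-2-(methoxycarbonyl)-5-methylhex-4-enoic acid | COC(=O)[C@@](OC)(CC=C(C)C)C(=O)O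
A6 | alternative 3 | methyl (2R)-2-methoxy-2,4-bis(3-methylbut-2-enyl)-3,5-dioxohexanoate (C4 unassigned) | COC(=O)[C@@](OC)(CC=C(C)C)C(=O)C(CC=C(C)C)C(C)=O
A7 | alternative 3 | (6R)-3,5-dihydroxy-6-methoxy-4,6-bis(3-methylbut-2-enyl)cyclohexa-2,4-dien-1-one | CO[C@@]1(CC=C(C)C)C(=O)C=C(O)C(CC=C(C)C)=C1O
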